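**Retrosynthetic overview**

1. The acid is unmasked last from its methyl ester. The C8 prenyl group, and with it the quaternary centre, is introduced by Pd-catalysed asymmetric allylic dearomatisation of a fully substituted 5,7-dihydroxychroman-4-one. The C6 side chain comes from a carbene-catalysed ynal annulation on the C6-H phenol.
2. Key disconnection C8–C7. The carbocycle C4a–C5–C6–C7–C8–C8a is a phloroglucinol-level ring in which C8 is the γ-carbon of the vinylogous ester O1–C8a=C4a–C4=O of the dihydropyranone ring, and C7 is a carboxyl-level carbon. An acylketene hung on C4a therefore has the CH2 on C8a as its only partner once O1 is locked in the pyranone ring.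
3. The pyranone–dioxinone precursor comes from cyclodehydration of a triketide made by double acylation of 2,2,6-trimethyl-4H-1,3-dioxin-4-one. One acyl group is a Weinreb amide from ethyl (R)-3-hydroxybutanoate (C2, C3); the other is a homologated acid from (−)-α-pinene (both cyclobutane centres).
4. Ring order: cyclobutane (chiral pool) → dihydropyranone → carbocycle (key step) → transient δ-lactone (opened in the same step) → dearomatisation of the carbocycle.

Key step: step 11

Assumption: the 5-hydroxy-4,7-dioxo enol drawn for 25 is taken as the tautomer meant by the target structure, and the catalyst antipodes named in steps 12 and 13 are those expected to give 3S and 8R; the mirror-image catalyst would be used if a model reaction showed the opposite sense.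

**Route**

Step 1
Reactants: 1 (1S,5S)-(−)-α-pinene
Product: 2 2-[(1R,3R)-3-acetyl-2,2-dimethylcyclobutyl]acetic acid (cis-pinonic acid)
Conditions: RuCl3·xH2O (2 mol %), NaIO4 (4 equiv), EtOAc/MeCN/H2O, rt
Reagents that add atoms: sodium periodate [Na+].[O-]I(=O)(=O)=O; water O
Why: Catalytic RuO4 oxidative cleavage of the trisubstituted alkene should give the keto acid without touching either ring stereocentre, so the 1,3-cis cyclobutane of the terpene is carried over unchanged.

Step 2
Reactants: 2 2-[(1R,3R)-3-acetyl-2,2-dimethylcyclobutyl]acetic acid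
Product: 3 2-[(1R,3S)-2,2-dimethyl-3-(prop-1-en-2-yl)cyclobutyl]acetic acid
Conditions: Ph3PCH3Br (2.5 equiv), KOtBu (3.5 equiv), THF, 0 °C to rt; aq. HCl work-up
Reagents that add atoms: methyltriphenylphosphonium bromide C[P+](c1ccccc1)(c1ccccc1)c1ccccc1.[Br-]
Why: Wittig methylenation of the methyl ketone (the carboxylate is a spectator) should install the isopropenyl group; it is run cold and short because the ring CH next to the ketone is the only epimerisable centre.

Step 3
Reactants: 3 2-[(1R,3S)-2,2-dimethyl-3-(prop-1-en-2-yl)cyclobutyl]acetic acid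
Product: 5 1-diazo-3-[(1R,3S)-2,2-dimethyl-3-(prop-1-en-2-yl)cyclobutyl]propan-2-one, via mixed anhydride 4 (not isolated)
Conditions: iBuOCOCl, Et3N, THF, −15 °C; then CH2N2, Et2O, 0 °C to rt
Reagents that add atoms: diazomethane C=[N+]=[N-]
Why: First stage of an Arndt–Eistert homologation, acylation of diazomethane by the mixed carbonic anhydride under conditions that spare the 1,1-disubstituted alkene.

Step 4
Reactants: 5 1-diazo-3-[(1R,3S)-2,2-dimethyl-3-(prop-1-en-2-yl)cyclobutyl]propan-2-one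
Product: 6 3-[(1S,3S)-2,2-dimethyl-3-(prop-1-en-2-yl)cyclobutyl]propanoic acid
Conditions: AgO2CPh (10 mol %), Et3N, THF/H2O (9:1), rt, dark
Reagents that add atoms: water O
Why: Wolff rearrangement with capture of the ketene by water should give the one-carbon-homologated acid; the descriptor at C1 changes only through priorities, not geometry.

Step 5
Reactants: 7 ethyl (3R)-3-hydroxybutanoate
Product: 8 ethyl (2R,3R)-3-hydroxy-2-methylbutanoate
Conditions: LiN(iPr)2 (2.2 equiv), THF, −50 to −20 °C; MeI, DMPU, −78 to −20 °C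
Reagents that add atoms: iodomethane CI
Why: Fráter–Seebach alkylation, in which the chelated dianion is methylated anti to the C3 methyl group, should give the anti (2R,3R) isomer that maps onto the trans-2,3-dimethylpyranone.

Step 6
Reactants: 8 ethyl (2R,3R)-3-hydroxy-2-methylbutanoate
Product: 9 ethyl (2R,3R)-3-[(tert-butyldimethylsilyl)oxy]-2-methylbutanoate
Conditions: TBSCl, imidazole, DMF, rt
Reagents that add atoms: tert-butyldimethylsilyl chloride CC(C)(C)[Si](C)(C)Cl
Why: Standard silylation masks the alcohol so that it cannot be acylated or eliminated in steps 7 to 9.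

Step 7
Reactants: 9 ethyl (2R,3R)-3-[(tert-butyldimethylsilyl)oxy]-2-methylbutanoate
Product: 10 (2R,3R)-3-[(tert-butyldimethylsilyl)oxy]-N-methoxy-N,2-dimethylbutanamide
Conditions: MeNH(OMe)·HCl (2.5 equiv), iPrMgCl (5 equiv), THF, −20 to 0 °C
Reagents that add atoms: N,O-dimethylhydroxylamine hydrochloride CNOC.Cl
Why: Direct aminolysis of the ester by the chloromagnesium amide should give the Weinreb amide at low temperature without enolising the α-centre.

Step 8
Reactants: 10 (2R,3R)-3-[(tert-butyldimethylsilyl)oxy]-N-methoxy-N,2-dimethylbutanamide; 11 2,2,6-trimethyl-4H-1,3-dioxin-4-one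
Product: 12 6-[(3R,4R)-4-[(tert-butyldimethylsilyl)oxy]-3-methyl-2-oxopentyl]-2,2-dimethyl-4H-1,3-dioxin-4-one
Conditions: 11 (2.2 equiv), LiN(SiMe3)2 (2.2 equiv), THF, −78 °C; then 10, −78 to −40 °C; aq. NH4Cl
Reagents that add atoms: none
Why: γ-Acylation of the dioxinone lithium dienolate by the Weinreb amide (a Claisen-type acylation whose chelated tetrahedral intermediate prevents over-addition) should give the keto-dioxinone.

Step 9
Reactants: 6 3-[(1S,3S)-2,2-dimethyl-3-(prop-1-en-2-yl)cyclobutyl]propanoic acid; 12 6-[(3R,4R)-4-[(tert-butyldimethylsilyl)oxy]-3-methyl-2-oxopentyl]-2,2-dimethyl-4H-1,3-dioxin-4-one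
Product: 14 6-[(3R,4R)-4-[(tert-butyldimethylsilyl)oxy]-1-{3-[(1S,3S)-2,2-dimethyl-3-(prop-1-en-2-yl)cyclobutyl]propanoyl}-3-methyl-2-oxopentyl]-2,2-dimethyl-4H-1,3-dioxin-4-one, via acid chloride 13 (not isolated)
Conditions: 6, 1-chloro-N,N,2-trimethylprop-1-en-1-amine, CH2Cl2, 0 °C to rt; then 12, MgCl2 (2 equiv), pyridine (2.7 equiv), CH2Cl2, 0 °C to rt
Reagents that add atoms: none
Why: Soft-enolisation C-acylation of the magnesium chelate at the doubly activated methylene (between the ketone and the dioxinone) by the acid chloride should give the triacylmethane, which exists as enol tautomers and carries no new defined stereocentre; the chloride is made under neutral conditions to spare the isopropenyl group.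

Step 10
Reactants: 14 6-[(3R,4R)-4-[(tert-butyldimethylsilyl)oxy]-1-{3-[(1S,3S)-2,2-dimethyl-3-(prop-1-en-2-yl)cyclobutyl]propanoyl}-3-methyl-2-oxopentyl]-2,2-dimethyl-4H-1,3-dioxin-4-one
Product: 16 6-[(2R,3R)-6-{2-[(1S,3S)-2,2-dimethyl-3-(prop-1-en-2-yl)cyclobutyl]ethyl}-2,3-dimethyl-4-oxo-3,4-dihydro-2H-pyran-5-yl]-2,2-dimethyl-4H-1,3-dioxin-4-one, via hydroxy triketone 15 (not isolated)
Conditions: HF·pyridine, pyridine/THF, 0 °C to rt; then PPTS (20 mol %), 4 Å MS, toluene, 40 °C
Reagents that add atoms: none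
Why: Desilylation followed by acid-catalysed cyclodehydration of the δ-hydroxy-β-diketone (6-exo-trig hemiketalisation on the alkyl ketone, then loss of water) should give the 2,3-dihydro-4H-pyran-4-one; C2 keeps its configuration because its C–O bond is never broken, the trans arrangement is also the more stable one at epimerisable C3, and the dioxinone survives below its thermolysis temperature.

Step 11
Reactants: 16 6-[(2R,3R)-6-{2-[(1S,3S)-2,2-dimethyl-3-(prop-1-en-2-yl)cyclobutyl]ethyl}-2,3-dimethyl-4-oxo-3,4-dihydro-2H-pyran-5-yl]-2,2-dimethyl-4H-1,3-dioxin-4-one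
Product: 20 (2R,3R)-5,7-dihydroxy-2,3-dimethyl-8-{[(1R,3S)-2,2-dimethyl-3-(prop-1-en-2-yl)cyclobutyl]methyl}-2,3-dihydro-4H-chromen-4-one, via acylketene 17 (not isolated), via dienol ketene 18 (not isolated), via cyclohexadienone 19 (not isolated)
Conditions: toluene (0.005 M), 110 °C, N2 sweep to remove acetone, 4 Å MS
Reagents that add atoms: none
Why: Proposed new method: at 110 °C the dioxinone should undergo its known retro-[4+2] loss of acetone to acylketene 17; because O1 is an ether no oxygen nucleophile can capture the ketene, so a [1,5]-hydrogen shift from the CH2 on C6 of the pyranone (the γ-position of a doubly acceptor-substituted vinylogous ester) to the neighbouring acyl oxygen should give the pyranone-methide dienol 18, whose dienylketene closes by 6π-electrocyclisation (equivalently a 6-(enolendo)-exo-trig C-acylation) to form the C8–C7 bond, and enolisation of 19 aromatises the new ring. The closest known reaction types are the thermolysis of keto-dioxinones to acylketenes with intramolecular capture and aromatisation in biomimetic resorcylate synthesis, and the 6π-closure of dienylketenes that ends the benzannulation of vinylketenes with alkynes. The one ring closed is the carbocycle C4a–C5–C6–C7–C8–C8a, closed thermally in the disrotatory 6π mode; no stereocentre is created, since the sp3 carbon formed at C8 in 19 is erased by aromatisation and C2 and C3 are untouched under neutral conditions. The selectivity needed is C-acylation at the γ-carbon rather than O-acylation, acylation at C3 or ketene dimerisation; it is secured by the blocked enol-ether oxygen, by the fact that attack through C3 would require a bridgehead double bond, by high dilution and by removal of acetone.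

Step 12
Reactants: 20 (2R,3R)-5,7-dihydroxy-2,3-dimethyl-8-{[(1R,3S)-2,2-dimethyl-3-(prop-1-en-2-yl)cyclobutyl]methyl}-2,3-dihydro-4H-chromen-4-one; 21 oct-2-ynal
Product: 23 methyl (3S)-3-[(2R,3R)-5,7-dihydroxy-2,3-dimethyl-8-{[(1R,3S)-2,2-dimethyl-3-(prop-1-en-2-yl)cyclobutyl]methyl}-4-oxo-3,4-dihydro-2H-chromen-6-yl]octanoate, via lactone 22 (not isolated)
Conditions: 21 (1.3 equiv), (5aR,10bS)-2-mesityl-5a,10b-dihydro-4H,6H-indeno[2,1-b][1,2,4]triazolo[4,3-d][1,4]oxazin-2-ium chloride (10 mol %), iPr2NEt (10 mol %), toluene, 40 °C; then MeOH, Et3N, rt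
Reagents that add atoms: methanol CO
Why: Carbene-catalysed redox activation of the ynal to an α,β-unsaturated acyl azolium, followed by Coates–Claisen-type C–C bond formation at C6 (the only free ring position, flanked by two hydroxyls) and lactonisation, should give a dihydrocoumarin-type lactone that is opened by methanol in the same flask (either lactone regiochemistry converges on the same ester); the C3 side-chain centre is set by the chiral carbene.

Step 13
Reactants: 23 methyl (3S)-3-[(2R,3R)-5,7-dihydroxy-2,3-dimethyl-8-{[(1R,3S)-2,2-dimethyl-3-(prop-1-en-2-yl)cyclobutyl]methyl}-4-oxo-3,4-dihydro-2H-chromen-6-yl]octanoate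
Product: 24 methyl (3S)-3-[(2R,3R,8R)-5-hydroxy-2,3-dimethyl-8-(3-methylbut-2-en-1-yl)-8-{[(1R,3S)-2,2-dimethyl-3-(prop-1-en-2-yl)cyclobutyl]methyl}-4,7-dioxo-3,4,7,8-tetrahydro-2H-chromen-6-yl]octanoate
Conditions: Pd2(dba)3·CHCl3 (2.5 mol %), N,N'-[(1R,2R)-cyclohexane-1,2-diyl]bis[2-(diphenylphosphanyl)benzamide] (7.5 mol %), prenyl acetate (1.1 equiv), Cs2CO3 (1.1 equiv), THF, 0 °C to rt
Reagents that add atoms: prenyl acetate CC(C)=CCOC(C)=O
Why: Tsuji–Trost-type allylic alkylative dearomatisation of the 7-phenoxide should place the prenyl group at its less hindered terminus on C8 rather than on C6 (which carries an α-branched chain) or on oxygen (O-prenyl ethers re-ionise under zerovalent palladium, while the C-alkylated vinylogous acid is the sink), with the face at C8 chosen by the chiral diphosphine.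

Step 14
Reactants: 24 methyl (3S)-3-[(2R,3R,8R)-5-hydroxy-2,3-dimethyl-8-(3-methylbut-2-en-1-yl)-8-{[(1R,3S)-2,2-dimethyl-3-(prop-1-en-2-yl)cyclobutyl]methyl}-4,7-dioxo-3,4,7,8-tetrahydro-2H-chromen-6-yl]octanoate
Product: 25 (3S)-3-[(2R,3R,8R)-5-hydroxy-2,3-dimethyl-8-(3-methylbut-2-en-1-yl)-8-{[(1R,3S)-2,2-dimethyl-3-(prop-1-en-2-yl)cyclobutyl]methyl}-4,7-dioxo-3,4,7,8-tetrahydro-2H-chromen-6-yl]octanoic acid
Conditions: LiOH·H2O (3 equiv), THF/H2O (3:1), 0 °C to rt; 1 M HCl to pH 3
Reagents that add atoms: lithium hydroxide [Li+].[OH-]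
Why: Saponification of the unhindered methyl ester should proceed while the ring is protected as its vinylogous carboxylate, and the cold, short exposure is chosen to avoid retro-oxa-Michael opening of the pyranone.

**Compound list**

1 | (1S,5S)-(−)-α-pinene | CC1=CC[C@H]2C[C@@H]1C2(C)C | starting material
2 | 2-[(1R,3R)-3-acetyl-2,2-dimethylcyclobutyl]acetic acid | CC(=O)[C@@H]1C[C@H](CC(=O)O)C1(C)C | intermediate
3 | 2-[(1R,3S)-2,2-dimethyl-3-(prop-1-en-2-yl)cyclobutyl]acetic acid | C=C(C)[C@@H]1C[C@H](CC(=O)O)C1(C)C | intermediate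
4 | 2-[(1R,3S)-2,2-dimethyl-3-(prop-1-en-2-yl)cyclobutyl]acetic isobutyl carbonic anhydride | C=C(C)[C@@H]1C[C@H](CC(=O)OC(=O)OCC(C)C)C1(C)C | intermediate
5 | 1-diazo-3-[(1R,3S)-2,2-dimethyl-3-(prop-1-en-2-yl)cyclobutyl]propan-2-one | C=C(C)[C@@H]1C[C@H](CC(=O)C=[N+]=[N-])C1(C)C | intermediate
6 | 3-[(1S,3S)-2,2-dimethyl-3-(prop-1-en-2-yl)cyclobutyl]propanoic acid | C=C(C)[C@@H]1C[C@H](CCC(=O)O)C1(C)C | intermediate
7 | ethyl (3R)-3-hydroxybutanoate | CCOC(=O)C[C@@H](C)O | starting material
8 | ethyl (2R,3R)-3-hydroxy-2-methylbutanoate | CCOC(=O)[C@H](C)[C@@H](C)O | intermediate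
9 | ethyl (2R,3R)-3-[(tert-butyldimethylsilyl)oxy]-2-methylbutanoate | CCOC(=O)[C@H](C)[C@@H](C)O[Si](C)(C)C(C)(C)C | intermediate
10 | (2R,3R)-3-[(tert-butyldimethylsilyl)oxy]-N-methoxy-N,2-dimethylbutanamide | CON(C)C(=O)[C@H](C)[C@@H](C)O[Si](C)(C)C(C)(C)C | intermediate
11 | 2,2,6-trimethyl-4H-1,3-dioxin-4-one | CC1=CC(=O)OC(C)(C)O1 | starting material
12 | 6-[(3R,4R)-4-[(tert-butyldimethylsilyl)oxy]-3-methyl-2-oxopentyl]-2,2-dimethyl-4H-1,3-dioxin-4-one | CC1(C)OC(=O)C=C(CC(=O)[C@H](C)[C@@H](C)O[Si](C)(C)C(C)(C)C)O1 | intermediate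
13 | 3-[(1S,3S)-2,2-dimethyl-3-(prop-1-en-2-yl)cyclobutyl]propanoyl chloride | C=C(C)[C@@H]1C[C@H](CCC(=O)Cl)C1(C)C | intermediate
14 | 6-[(3R,4R)-4-[(tert-butyldimethylsilyl)oxy]-1-{3-[(1S,3S)-2,2-dimethyl-3-(prop-1-en-2-yl)cyclobutyl]propanoyl}-3-methyl-2-oxopentyl]-2,2-dimethyl-4H-1,3-dioxin-4-one (enol tautomers; C1 of the pentyl chain not a defined centre) | C=C(C)[C@@H]1C[C@H](CCC(=O)C(C(=O)[C@H](C)[C@@H](C)O[Si](C)(C)C(C)(C)C)C2=CC(=O)OC(C)(C)O2)C1(C)C | intermediate
15 | 6-[(3R,4R)-1-{3-[(1S,3S)-2,2-dimethyl-3-(prop-1-en-2-yl)cyclobutyl]propanoyl}-4-hydroxy-3-methyl-2-oxopentyl]-2,2-dimethyl-4H-1,3-dioxin-4-one | C=C(C)[C@@H]1C[C@H](CCC(=O)C(C(=O)[C@H](C)[C@@H](C)O)C2=CC(=O)OC(C)(C)O2)C1(C)C | intermediate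
16 | 6-[(2R,3R)-6-{2-[(1S,3S)-2,2-dimethyl-3-(prop-1-en-2-yl)cyclobutyl]ethyl}-2,3-dimethyl-4-oxo-3,4-dihydro-2H-pyran-5-yl]-2,2-dimethyl-4H-1,3-dioxin-4-one | C=C(C)[C@@H]1C[C@H](CCC2=C(C3=CC(=O)OC(C)(C)O3)C(=O)[C@H](C)[C@@H](C)O2)C1(C)C | intermediate
17 | acylketene: 3-oxo-3-[(2R,3R)-2,3-dimethyl-4-oxo-6-(2-cyclobutylethyl)-3,4-dihydro-2H-pyran-5-yl]prop-1-en-1-one, cyclobutyl group as in 16 | C=C(C)[C@@H]1C[C@H](CCC2=C(C(=O)C=C=O)C(=O)[C@H](C)[C@@H](C)O2)C1(C)C | intermediate
18 | dienol ketene: the 6-alkylidene tautomer of 17 with the acyl group enolised (2R,3R; cyclobutyl group as in 16) | C=C(C)[C@@H]1C[C@H](CC=C2O[C@H](C)[C@@H](C)C(=O)C2=C(O)C=C=O)C1(C)C | intermediate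
19 | cyclohexadienone: (2R,3R)-5-hydroxy-2,3-dimethyl-8-{[2,2-dimethyl-3-(prop-1-en-2-yl)cyclobutyl]methyl}-2,3-dihydro-4H-chromene-4,7(8H)-dione, C8 undefined, cyclobutane centres as in 20 | C=C(C)[C@@H]1C[C@H](CC2C(=O)C=C(O)C3=C2O[C@H](C)[C@@H](C)C3=O)C1(C)C | intermediate
20 | (2R,3R)-5,7-dihydroxy-2,3-dimethyl-8-{[(1R,3S)-2,2-dimethyl-3-(prop-1-en-2-yl)cyclobutyl]methyl}-2,3-dihydro-4H-chromen-4-one | C=C(C)[C@@H]1C[C@H](Cc2c(O)cc(O)c3c2O[C@H](C)[C@@H](C)C3=O)C1(C)C | intermediate
21 | oct-2-ynal | CCCCCC#CC=O | starting material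
22 | lactone: δ-lactone between O7 of 20 and a (3S)-3-substituted octanoyl chain on C6 (a (4S)-4-pentyl-3,4-dihydro-2H-pyran-2-one ring fused at C6–C7) | C=C(C)[C@@H]1C[C@H](Cc2c3OC(=O)C[C@H](CCCCC)c3c(O)c3c2O[C@H](C)[C@@H](C)C3=O)C1(C)C | intermediate
23 | methyl (3S)-3-[(2R,3R)-5,7-dihydroxy-2,3-dimethyl-8-{[(1R,3S)-2,2-dimethyl-3-(prop-1-en-2-yl)cyclobutyl]methyl}-4-oxo-3,4-dihydro-2H-chromen-6-yl]octanoate | C=C(C)[C@@H]1C[C@H](Cc2c(O)c([C@@H](CCCCC)CC(=O)OC)c(O)c3c2O[C@H](C)[C@@H](C)C3=O)C1(C)C | intermediate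
24 | methyl (3S)-3-[(2R,3R,8R)-5-hydroxy-2,3-dimethyl-8-(3-methylbut-2-en-1-yl)-8-{[(1R,3S)-2,2-dimethyl-3-(prop-1-en-2-yl)cyclobutyl]methyl}-4,7-dioxo-3,4,7,8-tetrahydro-2H-chromen-6-yl]octanoate | C=C(C)[C@@H]1C[C@H](C[C@@]2(CC=C(C)C)C(=O)C([C@@H](CCCCC)CC(=O)OC)=C(O)C3=C2O[C@H](C)[C@@H](C)C3=O)C1(C)C | intermediate
25 | (3S)-3-[(2R,3R,8R)-5-hydroxy-2,3-dimethyl-8-(3-methylbut-2-en-1-yl)-8-{[(1R,3S)-2,2-dimethyl-3-(prop-1-en-2-yl)cyclobutyl]methyl}-4,7-dioxo-3,4,7,8-tetrahydro-2H-chromen-6-yl]octanoic acid | C=C(C)[C@@H]1C[C@H](C[C@@]2(CC=C(C)C)C(=O)C([C@@H](CCCCC)CC(=O)O)=C(O)C3=C2O[C@H](C)[C@@H](C)C3=O)C1(C)C | target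

**Step count**

Total steps: 14. Longest linear sequence: 10 steps (steps 1–4 then 9–14; the branch through steps 5–8 then 9–14 is equally long).

**Steps most likely to fail**

Step 11. The acylketene may be lost to dimerisation or to capture by traces of water before the [1,5]-hydrogen shift and ring closure take place. The fallback sets out from 16 and returns at 20 by known chemistry. Heating 16 with methanol in toluene at 110 °C should trap the ketene as the β-keto ester methyl 3-[(2R,3R)-6-{2-[(1S,3S)-2,2-dimethyl-3-(prop-1-en-2-yl)cyclobutyl]ethyl}-2,3-dimethyl-4-oxo-3,4-dihydro-2H-pyran-5-yl]-3-oxopropanoate F1. Treatment of F1 with LiN(SiMe3)2 (3 equiv, THF, −78 to 0 °C) should deprotonate the γ-CH2 of the pyranone and close the ring by an intramolecular vinylogous Claisen condensation on the ester (the base-mediated Claisen cyclisation of triketo esters to acylphloroglucinols), giving 20 after aromatisation on work-up.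

Step 13. Facial selectivity at C8 may be poor, and alkylation may be diverted to C6 or oxygen, because the 3,3-disubstituted allyl unit is a demanding electrophile for asymmetric allylic dearomatisation. The fallback sets out from 23 and returns at 24. With allyl methyl carbonate and the same Pd2(dba)3·CHCl3/chiral diphosphine system (the unsubstituted allyl group is the best-precedented electrophile for this reaction type), 23 should give methyl (3S)-3-[(2R,3R,8R)-5-hydroxy-2,3-dimethyl-8-(prop-2-en-1-yl)-8-{[(1R,3S)-2,2-dimethyl-3-(prop-1-en-2-yl)cyclobutyl]methyl}-4,7-dioxo-3,4,7,8-tetrahydro-2H-chromen-6-yl]octanoate F2. Cross-metathesis of F2 with 2-methylbut-2-ene (second-generation Grubbs catalyst, RuCl2(=CHPh)(H2IMes)(PCy3), CH2Cl2, 40 °C) should then convert the allyl into the prenyl group and give 24; the hindered 1,1-disubstituted isopropenyl group should not take part.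

Step 12. The acyl azolium may simply O-acylate the phenol without C–C bond formation, or the aliphatic ynal may give low enantioselectivity. The fallback sets out from 20 and returns at 22. Iminium-catalysed Friedel–Crafts-type conjugate addition of 20 to (E)-oct-2-enal with (R)-α,α-diphenylprolinol trimethylsilyl ether and benzoic acid in toluene should give the lactol (hemiacetal between O7 and the aldehyde of the (3S)-3-aryloctanal) F3. Oxidation of F3 with Ag2CO3 on Celite (toluene, 80 °C) should give lactone 22, which is opened with MeOH/Et3N as in step 12.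

Further compounds
F1 | step 11 | methyl 3-[(2R,3R)-6-{2-[(1S,3S)-2,2-dimethyl-3-(prop-1-en-2-yl)cyclobutyl]ethyl}-2,3-dimethyl-4-oxo-3,4-dihydro-2H-pyran-5-yl]-3-oxopropanoate | C=C(C)[C@@H]1C[C@H](CCC2=C(C(=O)CC(=O)OC)C(=O)[C@H](C)[C@@H](C)O2)C1(C)C
F2 | step 13 | methyl (3S)-3-[(2R,3R,8R)-5-hydroxy-2,3-dimethyl-8-(prop-2-en-1-yl)-8-{[(1R,3S)-2,2-dimethyl-3-(prop-1-en-2-yl)cyclobutyl]methyl}-4,7-dioxo-3,4,7,8-tetrahydro-2H-chromen-6-yl]octanoate | C=C(C)[C@@H]1C[C@H](C[C@@]2(CC=C)C(=O)C([C@@H](CCCCC)CC(=O)OC)=C(O)C3=C2O[C@H](C)[C@@H](C)C3=O)C1(C)C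
F3 | step 12 | lactol: cyclic hemiacetal between O7 of 20 and the aldehyde of a (3S)-3-substituted octanal chain on C6 (hemiacetal carbon undefined) | C=C(C)[C@@H]1C[C@H](Cc2c3OC(O)C[C@H](CCCCC)c3c(O)c3c2O[C@H](C)[C@@H](C)C3=O)C1(C)C
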